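The easy mistake with these runs is to interpolate the peak of isomer of the product A and never look at what stands beside it in the same reading.

in all of them: starting material 44 mM
- south-east: protic impurity 44 mM; catalyst 0.15 mM; run made earlier
- east: protic impurity 44 mM; catalyst 0.33 mM; run made earlier
- flask: protic impurity 44.0 mM; catalyst 0.22 mM; time 1.5 h

- south-east (time / min: isomer of the product A / %, target / %): 1.50: 3.8, 2.0; 4.00: 7.3, 3.2; 12.0: 9.0, 4.7; 30.0: 6.0, 2.4; 90.0: 2.2, 1.8
- east (time / min: isomer of the product A / %, target / %): 1.50: 10.8, 1.5; 4.00: 15.7, 2.8; 12.0: 10.8, 4.5; 30.0: 6.5, 3.0; 90.0: 2.5, 1.2

(standard deviation of a reading: 0.5 percentage points)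

* when, up to 1.5 h, the flask holds most isomer of the product A
* the amount of isomer of the product A, in percent of the starting material charged, at that time
* earliest time at which at least nineteen twentieths of that best amount are there
* latest time at which they still are

- reactions considered so far: starting material <-> target; target <-> isomer of the product A; isomer of the product A + catalyst <-> isomer of the product B + catalyst; isomer of the product B + catalyst <-> starting material + catalyst; starting material + protic impurity -> quenched substrate

At the first reading, isomer of the product A stands at 3.8 % in the south-east run and 10.8 % in the east run, so its start climbs with catalyst. Its highest readings are 9.0 % at 12.0 min in the south-east run and 15.7 % at 4.00 min in the east run. The flask's catalyst lies between those of the two runs , so I bracket its knee between those two readings.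

Now I divide isomer of the product A by target within each reading, which gives the ratio of the amounts present at that time; this ratio changes with time, so I look for where it levels. The east run starts at 7.20 and is still at 5.61 at 4.00 min. The south-east run starts at 1.90. From 12.0 min to 30.0 min both runs scatter around one level. Pooled, that gives the settling ratio 2.21, a reading of what looks like a quasi-equilibrium between the two. The first ratio of the east run stands above that level.

The last readings of isomer of the product A are 2.2 % and 2.5 %, so for the flask's end I expect about 2.35 %, and the settling ratio then gives target about 1.06 %.

The forecast is sharper than my bracket: best time 0.11 h, best amount 12.3 %, window 0.078 h to 0.175 h, on the ground that “Peak time therefore scales roughly as 1/catalyst”.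

The flask peaks at 0.103 h with 11.6 %, and its window runs from 0.0671 h to 0.158 h, so the forecast opens 1.16 times too late.

    starting material ⇌ target (K = 2.46, k = 0.0660 min⁻¹)
    target ⇌ isomer of the product A (K = 2.20, k = 0.0526 min⁻¹)
    isomer of the product A + catalyst ⇌ isomer of the product B + catalyst, rate k3*[catalyst]*[isomer of the product A] forward; the back reaction follows from the equilibrium constant (K = 0.426, k = 290 M⁻¹ min⁻¹)
    isomer of the product B + catalyst ⇌ starting material + catalyst, rate k4*[catalyst]*[isomer of the product B] forward; the back reaction follows from the equilibrium constant (k = 8210 M⁻¹ min⁻¹)
    starting material + protic impurity → quenched substrate (k = 68.1 M⁻¹ min⁻¹)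

At the best time the flask's ratio is 3.45, and at its end, with isomer of the product A at 2.48 % and target at 1.23 %, it is 2.02. The neighbouring flask, charged with 110 mM of starting material, ends with 29.1 % of isomer of the product A. The settling ratio turns that into 13.2 % of target, and the neighbour holds 13.2 %.

The data come from a simulation for substances that don't exist, and the scatter is random.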